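Numbering: carotenoid locants, unprimed for the 5,8-epoxy (furanoid) half, primed for the ε half. The retrosynthesis cuts C-11=C-12 (Wittig: furanoid C15 enal + ε-C25 phosphonium salt), then C-11'=C-12' (ε-C15 salt from (R)-α-ionone + C10 dialdehyde).
In the C15 enal the O–C-8 bond is cut as an epoxide opening and C-8=C-9 as a Wittig reaction; this leads back to a bicyclic butenolide with C-8 at the carboxyl level.
The butenolide is cut at C-1–C-2 and C-5–C-6 together. With C-8 as a carbonyl, O–C-8(=O)–C-7=C-6=C-1(CH3)2 is an allenoate and C-2=C-3–C-4=C-5(CH3)–O a 1-acyloxydiene, so the gem-dimethyl carbon C-1, the oxygen-bearing quaternary C-5 and the C-6=C-7 bond shared by the cyclohexane and the five-membered oxygen ring are what an intramolecular [4+2] addition to the distal allene bond leaves behind.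
Forward: an acyclic, achiral dienyl allenoate (3 steps) closes cyclohexene and butenolide in one operation (step 4); C-3=C-4 is hydrogenated, the lactone is opened and extended, the dihydrofuran is closed again at C-8 (step 9), the side chain is taken to the enal, and the polyene is joined last.
Stereochemistry: C-5 arises racemic in step 4. Sharpless epoxidation and invertive epoxide opening set C-8 (R) by reagent control, and the 5R,8R diastereomer is separated from its C-5 epimer there (at most half of the material is carried on). C-6' comes from (R)-α-ionone; E alkenes come from Wittig reactions and thermal equilibration.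
Key step: step 4

Assumption: (R)-α-ionone (single enantiomer) and (2E,4E,6E)-2,7-dimethylocta-2,4,6-trienedial are taken as purchasable.

Step 1
Reactants: 1 propyne; 2 chloroacetic acid
Product: 3 (1E)-1-iodoprop-1-en-2-yl chloroacetate
Conditions: propyne (excess), NIS (1.1 equiv), ClCH2CO2H (3 equiv), CH2Cl2, 0 °C to rt, dark
Reagents that add atoms: N-iodosuccinimide, O=C1CCC(=O)N1I
Why: electrophilic trans-iodoacyloxylation of a terminal alkyne: the carboxylate should open the iodonium ion at the methyl-bearing carbon from the face opposite to iodine, which places the ester oxygen trans to iodine (E).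

Step 2
Reactants: 3 (1E)-1-iodoprop-1-en-2-yl chloroacetate; 4 tributyl(vinyl)stannane
Product: 5 (2E)-penta-2,4-dien-2-yl chloroacetate
Conditions: Pd2(dba)3 (2.5 mol%), AsPh3 (10 mol%), NMP, rt
Reagents that add atoms: none
Why: Stille coupling of an alkenyl iodide with retention of geometry, so the vinyl group ends up trans to the ester oxygen and cis to the methyl group; the alkyl chloride and the enol ester should not react with zerovalent palladium at room temperature.

Step 3
Reactants: 5 (2E)-penta-2,4-dien-2-yl chloroacetate; 6 2-methylpropanoyl chloride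
Product: 10 (2E)-penta-2,4-dien-2-yl 4-methylpenta-2,3-dienoate, via phosphonium chloride 7 (not isolated), via ester ylide 8 (not isolated), via dimethylketene 9 (not isolated)
Conditions: PPh3, toluene, 60 °C; solvent exchanged for CH2Cl2; Et3N (2.2 equiv), 0 °C, then 6 added slowly, 0 °C to rt
Reagents that add atoms: none
Why: quaternisation of PPh3 by the α-chloro ester, deprotonation to the stabilised ylide and Wittig reaction with dimethylketene made in the flask from 6 and Et3N (allene synthesis from a ketene and an ester ylide) should give the 4,4-dimethylallenoate without touching the enol ester or the diene.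

Step 4
Reactants: 10 (2E)-penta-2,4-dien-2-yl 4-methylpenta-2,3-dienoate
Product: 11 rac-actinidiolide (4,4,7a-trimethyl-5,7a-dihydro-1-benzofuran-2(4H)-one)
Conditions: toluene (0.01 M), BHT (cat.), 130 °C, sealed tube
Reagents that add atoms: none
Why: Proposed new method: heating should bring the s-cis 1-acyloxydiene (C-2=C-3–C-4=C-5) over the distal C-6=C-1 π bond of the allenoate and join C-5 to C-6 and C-2 to C-1 in a concerted, asynchronous [4+2] cycloaddition, driven by release of allene strain and by the exchange of two π bonds for two σ bonds. The closest known reaction type is the Himbert intramolecular Diels–Alder reaction of aryl allenecarboxylates and allenecarboxanilides, in which an arene is the four-carbon partner; an acyclic diene needs no dearomatisation and should react more readily. The cyclohexene closes in the cycloaddition itself, and the butenolide closes as the tether ring of a type 1 intramolecular Diels–Alder reaction (ring atoms O, C-8, C-7, C-6, C-5), the conjugated C-7=C-6 bond staying untouched. C-5 is the only new stereocentre; since C-1 carries two methyl groups the substrate holds no controlling element and 11 should form as the racemate, the R configuration being selected in step 9. Site selectivity and regioselectivity are needed and are secured by the ester link, which puts only O and C-8 between C-5 and C-7, so that addition to the proximal C-7=C-6 bond or in the other orientation would demand a β-lactone or a bridged ring, and by the E enol ester geometry of 10, which holds the ester oxygen on the outside of the diene where the tether can reach.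

Step 5
Reactants: 11 rac-actinidiolide
Product: 12 rac-dihydroactinidiolide (4,4,7a-trimethyl-5,6,7,7a-tetrahydro-1-benzofuran-2(4H)-one)
Conditions: H2 (1 atm), RhCl(PPh3)3 (5 mol%), toluene–EtOH, rt
Reagents that add atoms: none
Why: homogeneous hydrogenation with RhCl(PPh3)3 should saturate only the cis-disubstituted C-3=C-4 bond, the trisubstituted conjugated butenolide alkene being far less reactive toward this catalyst.

Step 6
Reactants: 12 rac-dihydroactinidiolide
Product: 13 rac-4,4,7a-trimethyl-2,4,5,6,7,7a-hexahydro-1-benzofuran-2-ol (lactol)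
Conditions: iBu2AlH (1.1 equiv), CH2Cl2, −78 °C; aq. potassium sodium tartrate
Reagents that add atoms: none
Why: partial reduction of a lactone at low temperature stops at the lactol, and the quaternary C-5 rules out aromatisation to a furan.

Step 7
Reactants: 13 lactol; 14 ethyl 2-(triphenyl-λ5-phosphanylidene)propanoate
Product: 15 ethyl (2E,4Z)-4-(2-hydroxy-2,6,6-trimethylcyclohexylidene)-2-methylbut-2-enoate (racemic)
Conditions: toluene, PhCO2H (cat.), 80 °C
Reagents that add atoms: none
Why: Wittig olefination of the lactol through its open hydroxy enal form with a stabilised ylide should give the E trisubstituted C-8=C-9 bond, while the C-6=C-7 geometry (C-8 on the side of C-5) is carried over from the ring.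

Step 8
Reactants: 15 hydroxy dienoate
Product: 16 (2E,4Z)-4-(2-hydroxy-2,6,6-trimethylcyclohexylidene)-2-methylbut-2-en-1-ol (racemic)
Conditions: iBu2AlH (3.5 equiv), CH2Cl2, −78 to 0 °C; aq. potassium sodium tartrate
Reagents that add atoms: none
Why: 1,2-reduction of the conjugated ester to the primary allylic alcohol needed for the directed epoxidation.

Step 9
Reactants: 16 dienediol
Product: 18 (2S)-2-[(2R,7aR)-4,4,7a-trimethyl-2,4,5,6,7,7a-hexahydro-1-benzofuran-2-yl]propane-1,2-diol, via epoxy alcohol 17 (not isolated)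
Conditions: Ti(OiPr)4 (1.0 equiv), L-(+)-diisopropyl tartrate (1.2 equiv), t-BuOOH (2 equiv), 4 Å molecular sieves, CH2Cl2, −20 °C; then rt; chromatography
Reagents that add atoms: tert-butyl hydroperoxide, CC(C)(C)OO
Why: Sharpless asymmetric epoxidation of the primary allylic alcohol under reagent control by L-(+)-tartrate (the sense that gives 2S,3S epoxides from simple E allylic alcohols) should give the 8S,9S epoxide for either configuration at C-5, and the titanium-assisted 5-exo attack of the tertiary hydroxyl on C-8 with inversion sets 8R, so the 5R half of 16 gives 18 and the 5S half gives the C-5 epimer of 18, which is removed by chromatography and with it the wrong configuration at C-5.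

Step 10
Reactants: 18 furanoid diol
Product: 19 (2R)-2-hydroxy-2-[(2R,7aR)-4,4,7a-trimethyl-2,4,5,6,7,7a-hexahydro-1-benzofuran-2-yl]propanal
Conditions: IBX (1.5 equiv), DMSO, rt
Reagents that add atoms: none
Why: IBX should oxidise the primary hydroxyl of the 1,2-diol to the aldehyde without glycol cleavage and leave the tertiary hydroxyl and the allylic ether alone (the descriptor at C-9 changes only through the priority rules).

Step 11
Reactants: 19 hydroxy aldehyde
Product: 21 (2E)-3-[(2R,7aR)-4,4,7a-trimethyl-2,4,5,6,7,7a-hexahydro-1-benzofuran-2-yl]but-2-enal, via enol ether 20 (not isolated)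
Conditions: Ph3P(CH2OMe)Cl (2.5 equiv), KN(SiMe3)2, THF, −78 to 0 °C; then 0.5 M aq. oxalic acid, THF, 0 °C
Reagents that add atoms: (methoxymethyl)triphenylphosphonium chloride, COC[P+](c1ccccc1)(c1ccccc1)c1ccccc1.[Cl-]; water, O
Why: Wittig methoxymethylenation followed by mild acid hydrolysis of the 3-hydroxy enol ether with allylic transposition (loss of the tertiary hydroxyl through a methoxy-stabilised allyl cation) should give the enal, whose E geometry (formyl trans to the ring-bearing carbon) is thermodynamically preferred; C-8 and C-5 are not touched.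

Step 12
Reactants: 22 (R)-α-ionone
Product: 23 (1E)-3-methyl-1-[(1R)-2,6,6-trimethylcyclohex-2-en-1-yl]penta-1,4-dien-3-ol (both C-3 epimers)
Conditions: CH2=CHMgBr, THF, 0 °C
Reagents that add atoms: vinylmagnesium bromide, C=C[Mg]Br
Why: 1,2-addition of CH2=CHMgBr to the enone carbonyl; the new carbinol centre forms unselectively and disappears in step 13, and C-6' is untouched.

Step 13
Reactants: 23 vinyl carbinol
Product: 24 [(2E,4E)-3-methyl-5-[(1R)-2,6,6-trimethylcyclohex-2-en-1-yl]penta-2,4-dien-1-yl](triphenyl)phosphonium bromide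
Conditions: PPh3·HBr, MeOH, rt
Reagents that add atoms: triphenylphosphine hydrobromide, [Br-].[PH+](c1ccccc1)(c1ccccc1)c1ccccc1
Why: ionisation of the tertiary dienyl carbinol and capture of the delocalised cation by PPh3 at the primary terminus (the standard formation of a C15 Wittig salt) should give the E trisubstituted alkene, the ring alkene and C-6' surviving this mild acid.

Step 14
Reactants: 24 ε-C15 phosphonium bromide; 25 (2E,4E,6E)-2,7-dimethylocta-2,4,6-trienedial
Product: 28 (2E,4E,6E,8E,10E,12E)-2,7,11-trimethyl-13-[(1R)-2,6,6-trimethylcyclohex-2-en-1-yl]trideca-2,4,6,8,10,12-hexaenal, via ylide 26 (not isolated), via 8Z isomer 27 (not isolated)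
Conditions: NaOMe, MeOH–CH2Cl2, 0 °C to rt, 25 in excess (3 equiv); then heptane, reflux; chromatography
Reagents that add atoms: none
Why: Wittig reaction of the allylic ylide with an excess of the symmetrical dialdehyde should stop after one olefination, and heating should equilibrate the new disubstituted double bond to E.

Step 15
Reactants: 28 C25 aldehyde
Product: 29 (2E,4E,6E,8E,10E,12E)-2,7,11-trimethyl-13-[(1R)-2,6,6-trimethylcyclohex-2-en-1-yl]trideca-2,4,6,8,10,12-hexaen-1-ol
Conditions: NaBH4, EtOH–THF, 0 °C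
Reagents that add atoms: none
Why: 1,2-reduction of the polyenal to the primary allylic alcohol by borohydride.

Step 16
Reactants: 29 C25 alcohol
Product: 30 [(2E,4E,6E,8E,10E,12E)-2,7,11-trimethyl-13-[(1R)-2,6,6-trimethylcyclohex-2-en-1-yl]trideca-2,4,6,8,10,12-hexaen-1-yl](triphenyl)phosphonium bromide
Conditions: PPh3·HBr, MeOH–CH2Cl2, 0 °C to rt
Reagents that add atoms: triphenylphosphine hydrobromide, [Br-].[PH+](c1ccccc1)(c1ccccc1)c1ccccc1
Why: the polyenylic alcohol ionises readily and PPh3 should add at the terminal carbon, which keeps the full conjugation (as in the formation of retinyl phosphonium salts).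

Step 17
Reactants: 30 C25 phosphonium bromide; 21 furanoid C15 enal
Product: 33 (5R,8R,6'R)-5,8-epoxy-5,8-dihydro-β,ε-carotene, via ylide 31 (not isolated), via 11Z isomer 32 (not isolated)
Conditions: NaOMe (1.05 equiv), MeOH–CH2Cl2, −20 °C, then 21, to rt; then heptane, reflux, N2, dark; crystallisation
Reagents that add atoms: none
Why: Wittig condensation of the polyenyl ylide with the enal forms C-11=C-12 and thermal equilibration should give the all-E polyene; base is limited to one equivalent at low temperature and acid is avoided, so C-8 (γ to the formyl group and an allylic ether carbon) should not be scrambled.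

Compound list
1 | propyne | CC#C | starting material
2 | chloroacetic acid | OC(=O)CCl | starting material
3 | (1E)-1-iodoprop-1-en-2-yl chloroacetate | C/C(=C\I)OC(=O)CCl | intermediate
4 | tributyl(vinyl)stannane | C=C[Sn](CCCC)(CCCC)CCCC | starting material
5 | (2E)-penta-2,4-dien-2-yl chloroacetate | C/C(=C\C=C)OC(=O)CCl | intermediate
6 | 2-methylpropanoyl chloride | CC(C)C(Cl)=O | starting material
7 | {2-oxo-2-[(2E)-penta-2,4-dien-2-yloxy]ethyl}(triphenyl)phosphonium chloride | C/C(=C\C=C)OC(=O)C[P+](c1ccccc1)(c1ccccc1)c1ccccc1.[Cl-] | intermediate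
8 | (2E)-penta-2,4-dien-2-yl (triphenyl-λ5-phosphanylidene)acetate | C/C(=C\C=C)OC(=O)C=P(c1ccccc1)(c1ccccc1)c1ccccc1 | intermediate
9 | dimethylketene | CC(C)=C=O | intermediate
10 | (2E)-penta-2,4-dien-2-yl 4-methylpenta-2,3-dienoate | C/C(=C\C=C)OC(=O)C=C=C(C)C | intermediate
11 | rac-actinidiolide, 4,4,7a-trimethyl-5,7a-dihydro-1-benzofuran-2(4H)-one | CC1(C)CC=CC2(C)OC(=O)C=C12 | intermediate
12 | rac-dihydroactinidiolide, 4,4,7a-trimethyl-5,6,7,7a-tetrahydro-1-benzofuran-2(4H)-one | CC1(C)CCCC2(C)OC(=O)C=C12 | intermediate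
13 | rac-4,4,7a-trimethyl-2,4,5,6,7,7a-hexahydro-1-benzofuran-2-ol (anomers) | CC1(C)CCCC2(C)OC(O)C=C12 | intermediate
14 | ethyl 2-(triphenyl-λ5-phosphanylidene)propanoate | CCOC(=O)C(C)=P(c1ccccc1)(c1ccccc1)c1ccccc1 | starting material
15 | ethyl (2E,4Z)-4-(2-hydroxy-2,6,6-trimethylcyclohexylidene)-2-methylbut-2-enoate (racemic) | CCOC(=O)/C(C)=C/C=C1/C(C)(C)CCCC1(C)O | intermediate
16 | (2E,4Z)-4-(2-hydroxy-2,6,6-trimethylcyclohexylidene)-2-methylbut-2-en-1-ol (racemic) | OC/C(C)=C/C=C1/C(C)(C)CCCC1(C)O | intermediate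
17 | (1R,2Z)-2-{[(2S,3S)-3-(hydroxymethyl)-3-methyloxiran-2-yl]methylidene}-1,3,3-trimethylcyclohexan-1-ol | OC[C@]1(C)O[C@H]1/C=C2/C(C)(C)CCC[C@@]2(C)O | intermediate
18 | (2S)-2-[(2R,7aR)-4,4,7a-trimethyl-2,4,5,6,7,7a-hexahydro-1-benzofuran-2-yl]propane-1,2-diol | OC[C@](C)(O)[C@H]1C=C2C(C)(C)CCC[C@@]2(C)O1 | intermediate
19 | (2R)-2-hydroxy-2-[(2R,7aR)-4,4,7a-trimethyl-2,4,5,6,7,7a-hexahydro-1-benzofuran-2-yl]propanal | O=C[C@](C)(O)[C@H]1C=C2C(C)(C)CCC[C@@]2(C)O1 | intermediate
20 | (2S)-4-methoxy-2-[(2R,7aR)-4,4,7a-trimethyl-2,4,5,6,7,7a-hexahydro-1-benzofuran-2-yl]but-3-en-2-ol (E/Z mixture) | COC=C[C@](C)(O)[C@H]1C=C2C(C)(C)CCC[C@@]2(C)O1 | intermediate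
21 | (2E)-3-[(2R,7aR)-4,4,7a-trimethyl-2,4,5,6,7,7a-hexahydro-1-benzofuran-2-yl]but-2-enal | C/C(=C\C=O)[C@H]1C=C2C(C)(C)CCC[C@@]2(C)O1 | intermediate
22 | (R)-α-ionone, (3E)-4-[(1R)-2,6,6-trimethylcyclohex-2-en-1-yl]but-3-en-2-one | CC1=CCCC(C)(C)[C@H]1/C=C/C(C)=O | starting material
23 | (1E)-3-methyl-1-[(1R)-2,6,6-trimethylcyclohex-2-en-1-yl]penta-1,4-dien-3-ol (both C-3 epimers) | CC1=CCCC(C)(C)[C@H]1/C=C/C(C)(O)C=C | intermediate
24 | [(2E,4E)-3-methyl-5-[(1R)-2,6,6-trimethylcyclohex-2-en-1-yl]penta-2,4-dien-1-yl](triphenyl)phosphonium bromide | CC1=CCCC(C)(C)[C@H]1/C=C/C(C)=C/C[P+](c1ccccc1)(c1ccccc1)c1ccccc1.[Br-] | intermediate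
25 | (2E,4E,6E)-2,7-dimethylocta-2,4,6-trienedial | O=C/C(C)=C/C=C/C=C(C)/C=O | starting material
26 | ylide of 24 | CC1=CCCC(C)(C)[C@H]1/C=C/C(C)=C/C=P(c1ccccc1)(c1ccccc1)c1ccccc1 | intermediate
27 | (2E,4E,6E,8Z,10E,12E)-2,7,11-trimethyl-13-[(1R)-2,6,6-trimethylcyclohex-2-en-1-yl]trideca-2,4,6,8,10,12-hexaenal | CC1=CCCC(C)(C)[C@H]1/C=C/C(C)=C/C=C\C(C)=C\C=C\C=C(C)\C=O | intermediate
28 | (2E,4E,6E,8E,10E,12E)-2,7,11-trimethyl-13-[(1R)-2,6,6-trimethylcyclohex-2-en-1-yl]trideca-2,4,6,8,10,12-hexaenal | CC1=CCCC(C)(C)[C@H]1/C=C/C(C)=C/C=C/C(C)=C/C=C/C=C(C)/C=O | intermediate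
29 | (2E,4E,6E,8E,10E,12E)-2,7,11-trimethyl-13-[(1R)-2,6,6-trimethylcyclohex-2-en-1-yl]trideca-2,4,6,8,10,12-hexaen-1-ol | CC1=CCCC(C)(C)[C@H]1/C=C/C(C)=C/C=C/C(C)=C/C=C/C=C(C)/CO | intermediate
30 | [(2E,4E,6E,8E,10E,12E)-2,7,11-trimethyl-13-[(1R)-2,6,6-trimethylcyclohex-2-en-1-yl]trideca-2,4,6,8,10,12-hexaen-1-yl](triphenyl)phosphonium bromide | CC1=CCCC(C)(C)[C@H]1/C=C/C(C)=C/C=C/C(C)=C/C=C/C=C(C)/C[P+](c1ccccc1)(c1ccccc1)c1ccccc1.[Br-] | intermediate
31 | ylide of 30 | CC1=CCCC(C)(C)[C@H]1/C=C/C(C)=C/C=C/C(C)=C/C=C/C=C(C)/C=P(c1ccccc1)(c1ccccc1)c1ccccc1 | intermediate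
32 | (11Z)-isomer of 33 | CC1=CCCC(C)(C)[C@H]1/C=C/C(C)=C/C=C/C(C)=C/C=C/C=C(C)/C=C\C=C(/C)[C@H]1C=C2C(C)(C)CCC[C@@]2(C)O1 | intermediate
33 | (5R,8R,6'R)-5,8-epoxy-5,8-dihydro-β,ε-carotene | CC1=CCCC(C)(C)[C@H]1/C=C/C(C)=C/C=C/C(C)=C/C=C/C=C(C)/C=C/C=C(\C)[C@H]1C=C2C(C)(C)CCC[C@@]2(C)O1 | target

Total step count: 17. Longest linear sequence: 12 steps (steps 1 to 11, then step 17).

Steps most likely to fail

Step 4 (Proposed new method). The diene terminus that carries both the tether and the inside methyl group must twist into an s-cis array; if that is slow, dimerisation of the allene, isomerisation of the allenoate to the conjugated dienoate or polymerisation of the diene may outrun the cycloaddition. The fallback uses known chemistry and takes the carbocycle from a terpenoid instead of making it by cycloaddition. It sets out from 22 (the racemic ketone serves equally here) and comes back at 12. Acid isomerisation (H2SO4) moves the ring double bond into conjugation to give β-ionone F1. Peracid epoxidation of the tetrasubstituted ring alkene gives 5,6-epoxy-β-ionone F2. Baeyer–Villiger oxidation of the enone with alkenyl migration gives the epoxy enol acetate F3. Methanolysis (K2CO3, MeOH, 0 °C) gives the epoxy aldehyde F4. Oxidation with NaClO2 gives the epoxy acid F5. Acid-catalysed opening of the epoxide at C-5 by the carboxyl group gives the hydroxy lactone F6, and dehydration (SOCl2, pyridine) gives 12.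

Step 9. Under the Lewis acid the epoxide may ionise instead of being displaced (loss of the invertive course at C-8), the tertiary epoxide carbon C-9 may be attacked to give a six-membered ether, and the two diastereomers may co-elute. The fallback separates epoxidation from ring closure and closes the ring by an anionic displacement. It sets out from 16 and comes back at 18. The epoxidation is run with catalytic Ti(OiPr)4 and worked up cold, so that 17 is isolated together with the 1S diastereomer of the epoxy alcohol F7. Silylation of the primary hydroxyl (t-BuMe2SiCl, imidazole) gives the silyl ether of the 1R epoxy alcohol F8 and the silyl ether of the 1S epoxy alcohol F9. KH in THF turns the tertiary hydroxyl into the alkoxide, which opens the epoxide at the secondary carbon C-8 in a 5-exo displacement with inversion to give the silyl ether of the furanoid diol F10 and its 7aS diastereomer F11, which are separated here. Bu4NF then converts F10 into 18.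

Step 11. The aqueous acid may also ionise the allylic C-8–O bond (epimerisation at C-8 or ring opening), and the transposition may give the enal with poor E/Z control. The fallback avoids acid and moves the furanoid half into the ylide role. It sets out from 19 and comes back at 33, using 28 in place of 30. Methylenation (Ph3P=CH2) gives the tertiary vinyl carbinol F12. Acetylation of its potassium alkoxide (KN(SiMe3)2, Ac2O) gives the tertiary allylic acetate F13. Pd(PPh3)4 (zerovalent palladium) with one equivalent of PPh3 ionises the acetate to the π-allyl complex, which PPh3 attacks at the primary terminus to give the furanoid C15 phosphonium acetate F14. NaOMe gives the furanoid C15 ylide F15, which is condensed with 28 and equilibrated thermally to 33.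

Further compounds
F1 | step 4 | β-ionone, (3E)-4-(2,6,6-trimethylcyclohex-1-en-1-yl)but-3-en-2-one | CC1=C(/C=C/C(C)=O)C(C)(C)CCC1
F2 | step 4 | 5,6-epoxy-β-ionone (racemic) | CC(=O)/C=C/C12OC1(C)CCCC2(C)C
F3 | step 4 | (E)-2-(1,2-epoxy-2,6,6-trimethylcyclohexyl)ethenyl acetate (racemic) | CC(=O)O/C=C/C12OC1(C)CCCC2(C)C
F4 | step 4 | (1,2-epoxy-2,6,6-trimethylcyclohexyl)acetaldehyde (racemic) | O=CCC12OC1(C)CCCC2(C)C
F5 | step 4 | (1,2-epoxy-2,6,6-trimethylcyclohexyl)acetic acid (racemic) | OC(=O)CC12OC1(C)CCCC2(C)C
F6 | step 4 | 3a-hydroxy-4,4,7a-trimethylhexahydro-1-benzofuran-2(3H)-one (racemic) | CC1(C)CCCC2(C)OC(=O)CC12O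
F7 | step 9 | (1S,2Z)-2-{[(2S,3S)-3-(hydroxymethyl)-3-methyloxiran-2-yl]methylidene}-1,3,3-trimethylcyclohexan-1-ol | OC[C@]1(C)O[C@H]1/C=C2/C(C)(C)CCC[C@]2(C)O
F8 | step 9 | (1R,2Z)-2-{[(2S,3S)-3-({[tert-butyl(dimethyl)silyl]oxy}methyl)-3-methyloxiran-2-yl]methylidene}-1,3,3-trimethylcyclohexan-1-ol | CC(C)(C)[Si](C)(C)OC[C@]1(C)O[C@H]1/C=C2/C(C)(C)CCC[C@@]2(C)O
F9 | step 9 | (1S,2Z)-2-{[(2S,3S)-3-({[tert-butyl(dimethyl)silyl]oxy}methyl)-3-methyloxiran-2-yl]methylidene}-1,3,3-trimethylcyclohexan-1-ol | CC(C)(C)[Si](C)(C)OC[C@]1(C)O[C@H]1/C=C2/C(C)(C)CCC[C@]2(C)O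
F10 | step 9 | (2S)-1-{[tert-butyl(dimethyl)silyl]oxy}-2-[(2R,7aR)-4,4,7a-trimethyl-2,4,5,6,7,7a-hexahydro-1-benzofuran-2-yl]propan-2-ol | CC(C)(C)[Si](C)(C)OC[C@](C)(O)[C@H]1C=C2C(C)(C)CCC[C@@]2(C)O1
F11 | step 9 | (2S)-1-{[tert-butyl(dimethyl)silyl]oxy}-2-[(2R,7aS)-4,4,7a-trimethyl-2,4,5,6,7,7a-hexahydro-1-benzofuran-2-yl]propan-2-ol | CC(C)(C)[Si](C)(C)OC[C@](C)(O)[C@H]1C=C2C(C)(C)CCC[C@]2(C)O1
F12 | step 11 | (2S)-2-[(2R,7aR)-4,4,7a-trimethyl-2,4,5,6,7,7a-hexahydro-1-benzofuran-2-yl]but-3-en-2-ol | C=C[C@](C)(O)[C@H]1C=C2C(C)(C)CCC[C@@]2(C)O1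
F13 | step 11 | (2S)-2-[(2R,7aR)-4,4,7a-trimethyl-2,4,5,6,7,7a-hexahydro-1-benzofuran-2-yl]but-3-en-2-yl acetate | C=C[C@](C)(OC(C)=O)[C@H]1C=C2C(C)(C)CCC[C@@]2(C)O1
F14 | step 11 | [(2E)-3-[(2R,7aR)-4,4,7a-trimethyl-2,4,5,6,7,7a-hexahydro-1-benzofuran-2-yl]but-2-en-1-yl](triphenyl)phosphonium acetate | C/C(=C\C[P+](c1ccccc1)(c1ccccc1)c1ccccc1)[C@H]1C=C2C(C)(C)CCC[C@@]2(C)O1.CC([O-])=O
F15 | step 11 | ylide of F14 | C/C(=C\C=P(c1ccccc1)(c1ccccc1)c1ccccc1)[C@H]1C=C2C(C)(C)CCC[C@@]2(C)O1
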